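**Retrosynthetic overview**
1. Target 23 ⇐ its 14‑O‑silyl ether 22 (desilylation last).
2. 22 ⇐ acyclic bromo epoxy‑aldehyde 19 in one operation: C7, the normally electrophilic β‑carbon of the acrylate, is converted into an alkenylchromium nucleophile (β‑acylvinyl anion, an sp2 homoenolate equivalent) and adds to the electrophilic C6 aldehyde. This closes the ten‑membered carbocycle and sets C6; the alkoxide then closes the butenolide.
3. 19 ⇐ 2Z‑alkene from a C2≡C3 alkyne; C1–C2 by Sonogashira union of northern bromo iodide 13 with southern alkynyl oxirane 15. Both oxiranes are made on open chains (Sharpless at C4–C5, Shi at C1–C10).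
4. 13 ⇐ propargyl alcohol + allyl Grignard (C1, C10, C14, C9, C8), methyl propiolate (C7, C11, C12; sets C8), formaldehyde (C13). 15 ⇐ (Z)‑3‑methylpent‑2‑en‑4‑yn‑1‑ol.
5. Ring order: C4–C5 oxirane, C1–C10 oxirane, ten‑membered ring, γ‑lactone.

Assumption: carbons are labelled as in germacranolides (C1–C10 ring, C11 lactone α‑carbon, C12 lactone carbonyl, C13 CH2OAc, C14 CH2OH, C15 methyl); in this numbering the target is 1R,4R,5S,6S,8S,10S with a 2Z alkene.

**Step 1**
Reactants: 1 prop-2-yn-1-ol; 2 allylmagnesium bromide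
Product: 4 (2Z)-2-(iodomethylidene)pent-4-en-1-ol, via alkenylmagnesium chelate 3 (not isolated)
Conditions: 2 (2.5 equiv), CuI (10 mol %), Et2O, −10 °C → rt; then I2, THF, −40 → 0 °C
Reagents that add atoms: iodine, [I][I]
Why: Copper-catalysed anti-carbomagnesiation of the propargylic alkoxide (Duboudin-type allylmagnesiation) puts the allyl group on the internal carbon and magnesium on the terminal carbon inside a five-membered O–Mg chelate, so iodinolysis with retention fixes iodine cis to CH2OH.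

**Step 2**
Reactants: 4 (2Z)-2-(iodomethylidene)pent-4-en-1-ol
Product: 5 tert-butyl{[(2Z)-2-(iodomethylidene)pent-4-en-1-yl]oxy}dimethylsilane
Conditions: TBSCl, imidazole, DMF, 0 °C → rt
Reagents that add atoms: tert-butyldimethylsilyl chloride, CC(C)(C)[Si](C)(C)Cl
Why: Imidazole-assisted silylation of the primary alcohol masks the C14 hydroxyl until the last step.

**Step 3**
Reactants: 5 tert-butyl{[(2Z)-2-(iodomethylidene)pent-4-en-1-yl]oxy}dimethylsilane
Product: 7 (3Z)-3-({[tert-butyl(dimethyl)silyl]oxy}methyl)-4-iodobut-3-enal, via vicinal diol 6 (not isolated)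
Conditions: OsO4 (2 mol %), NaIO4 (4 equiv), 2,6-lutidine, dioxane/H2O 3:1, rt; crude aldehyde used at once
Reagents that add atoms: osmium tetroxide, O=[Os](=O)(=O)=O (catalytic oxygen carrier); sodium periodate, [Na+].[O-]I(=O)(=O)=O (terminal oxidant)
Why: Lemieux–Johnson dihydroxylation–cleavage takes the monosubstituted alkene much faster than the iodine-deactivated trisubstituted one, and lutidine suppresses over-oxidation.

**Step 4**
Reactants: 7 (3Z)-3-({[tert-butyl(dimethyl)silyl]oxy}methyl)-4-iodobut-3-enal; 8 methyl prop-2-ynoate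
Product: 9 methyl (4S,6Z)-6-({[tert-butyl(dimethyl)silyl]oxy}methyl)-4-hydroxy-7-iodohept-6-en-2-ynoate
Conditions: 8 (3 equiv), Me2Zn (3 equiv), (R,R)-ProPhenol (20 mol %), Ph3P=O (40 mol %), toluene, 4 °C
Reagents that add atoms: none
Why: Zinc–ProPhenol-catalysed asymmetric alkynylation in which the methylzinc acetylide of 8 must add to the Re face of the aldehyde to give the 4S carbinol (C8), the (R,R)-ligand being chosen on the expectation that it shows the same facial sense as in its reported alkynylations (otherwise the mirror-image ligand is used), under conditions mild enough for the enolisable β,γ-unsaturated aldehyde.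

**Step 5**
Reactants: 9 methyl (4S,6Z)-6-({[tert-butyl(dimethyl)silyl]oxy}methyl)-4-hydroxy-7-iodohept-6-en-2-ynoate
Product: 11 methyl (2Z,4S,6Z)-3-bromo-6-({[tert-butyl(dimethyl)silyl]oxy}methyl)-4-hydroxy-2-(hydroxymethyl)-7-iodohepta-2,6-dienoate, via bromomagnesium allenolate 10 (not isolated)
Conditions: MgBr2·OEt2 (2.5 equiv), monomeric CH2O (5 equiv, from cracked paraformaldehyde), CH2Cl2, −40 → 0 °C
Reagents that add atoms: magnesium dibromide, Br[Mg]Br; formaldehyde, C=O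
Why: Proposed new method: magnesium-activated conjugate addition of bromide to C7 of the ynoate gives bromoallenolate 10, whose C11 attacks formaldehyde held on the magnesium bound to the C8 hydroxyl, so C13 enters on the C8 side and bromine ends up cis to CO2Me (the opposite isomer would lactonise onto the C8 hydroxyl and be separated), the closest known reaction being the MgI2- or TiBr4-promoted halo-aldol (β-halo Morita–Baylis–Hillman) reaction of alkynoates with aldehydes.

**Step 6**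
Reactants: 11 methyl (2Z,4S,6Z)-3-bromo-6-({[tert-butyl(dimethyl)silyl]oxy}methyl)-4-hydroxy-2-(hydroxymethyl)-7-iodohepta-2,6-dienoate
Product: 12 methyl (2Z,4S,6Z)-2-(acetoxymethyl)-3-bromo-6-({[tert-butyl(dimethyl)silyl]oxy}methyl)-4-hydroxy-7-iodohepta-2,6-dienoate
Conditions: AcCl (1.05 equiv), 2,4,6-collidine, CH2Cl2, −78 °C
Reagents that add atoms: acetyl chloride, CC(=O)Cl
Why: Low-temperature acylation with acetyl chloride and collidine is selective for the unhindered primary allylic hydroxyl over the secondary one flanked by the tetrasubstituted alkene.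

**Step 7**
Reactants: 12 methyl (2Z,4S,6Z)-2-(acetoxymethyl)-3-bromo-6-({[tert-butyl(dimethyl)silyl]oxy}methyl)-4-hydroxy-7-iodohepta-2,6-dienoate
Product: 13 methyl (2Z,4S,6Z)-2-(acetoxymethyl)-3-bromo-6-({[tert-butyl(dimethyl)silyl]oxy}methyl)-7-iodo-4-[(2-methylprop-2-enoyl)oxy]hepta-2,6-dienoate
Conditions: methacrylic anhydride (1.5 equiv), Et3N, DMAP (10 mol %), CH2Cl2, 0 °C
Reagents that add atoms: methacrylic anhydride, C=C(C)C(=O)OC(=O)C(C)=C
Why: DMAP-catalysed (Steglich-type) acylation esterifies the remaining secondary hydroxyl with retention at C8.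

**Step 8**
Reactants: 14 (2Z)-3-methylpent-2-en-4-yn-1-ol
Product: 15 [(2S,3R)-3-ethynyl-3-methyloxiran-2-yl]methanol
Conditions: Ti(OiPr)4 (10 mol %), L-(+)-diethyl tartrate (12 mol %), t-BuOOH, 4 Å molecular sieves, CH2Cl2, −20 °C
Reagents that add atoms: tert-butyl hydroperoxide, CC(C)(C)OO
Why: Katsuki–Sharpless asymmetric epoxidation in which the titanium L-(+)-tartrate complex delivers oxygen to the face that gives the 2S carbinol-bearing oxirane carbon, and stereospecific syn addition to the Z-alkene thereby sets C5 (S) and C4 (R).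

**Step 9**
Reactants: 13 methyl (2Z,4S,6Z)-2-(acetoxymethyl)-3-bromo-6-({[tert-butyl(dimethyl)silyl]oxy}methyl)-7-iodo-4-[(2-methylprop-2-enoyl)oxy]hepta-2,6-dienoate; 15 [(2S,3R)-3-ethynyl-3-methyloxiran-2-yl]methanol
Product: 16 methyl (2Z,4S,6Z)-2-(acetoxymethyl)-3-bromo-6-({[tert-butyl(dimethyl)silyl]oxy}methyl)-9-[(2R,3S)-3-(hydroxymethyl)-2-methyloxiran-2-yl]-4-[(2-methylprop-2-enoyl)oxy]nona-2,6-dien-8-ynoate
Conditions: Pd(PPh3)4 (5 mol %), CuI (10 mol %), iPr2NEt, THF, 0 °C → rt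
Reagents that add atoms: none
Why: Sonogashira coupling in which zerovalent palladium inserts into the unhindered C1–iodine bond far faster than into the tetrasubstituted C7–bromine bond, the non-nucleophilic amine avoids addition–elimination at the bromoacrylate, and alkene geometries and stereocentres are untouched.

**Step 10**
Reactants: 16 methyl (2Z,4S,6Z)-2-(acetoxymethyl)-3-bromo-6-({[tert-butyl(dimethyl)silyl]oxy}methyl)-9-[(2R,3S)-3-(hydroxymethyl)-2-methyloxiran-2-yl]-4-[(2-methylprop-2-enoyl)oxy]nona-2,6-dien-8-ynoate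
Product: 17 methyl (2Z,4S)-2-(acetoxymethyl)-3-bromo-5-[(2S,3R)-2-({[tert-butyl(dimethyl)silyl]oxy}methyl)-3-{[(2R,3S)-3-(hydroxymethyl)-2-methyloxiran-2-yl]ethynyl}oxiran-2-yl]-4-[(2-methylprop-2-enoyl)oxy]pent-2-enoate
Conditions: D-fructose-derived Shi ketone (30 mol %), KHSO5 (as 2KHSO5·KHSO4·K2SO4), K2CO3, Bu4NHSO4, MeCN/(MeO)2CH2/aq. Na2B4O7–Na2EDTA buffer, 0 °C
Reagents that add atoms: potassium peroxymonosulfate, [K+].[O-]S(=O)(=O)OO
Why: Shi asymmetric epoxidation in which the chiral dioxirane attacks only the electron-rich trisubstituted enyne alkene (the acrylate alkenes are inert) and the spiro transition state for the trans pair C9/C2 delivers oxygen to the face that gives 1R,10S.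

**Step 11**
Reactants: 17 methyl (2Z,4S)-2-(acetoxymethyl)-3-bromo-5-[(2S,3R)-2-({[tert-butyl(dimethyl)silyl]oxy}methyl)-3-{[(2R,3S)-3-(hydroxymethyl)-2-methyloxiran-2-yl]ethynyl}oxiran-2-yl]-4-[(2-methylprop-2-enoyl)oxy]pent-2-enoate
Product: 18 methyl (2Z,4S)-2-(acetoxymethyl)-3-bromo-5-[(2S,3R)-2-({[tert-butyl(dimethyl)silyl]oxy}methyl)-3-{(Z)-2-[(2R,3S)-3-(hydroxymethyl)-2-methyloxiran-2-yl]ethenyl}oxiran-2-yl]-4-[(2-methylprop-2-enoyl)oxy]pent-2-enoate
Conditions: H2 (1 atm), Pd/CaCO3 poisoned with Pb(OAc)2 (Lindlar catalyst), quinoline, EtOAc, 0 °C, stopped after 1 equiv H2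
Reagents that add atoms: none
Why: Lindlar semi-hydrogenation adds hydrogen syn to the only alkyne and so gives the 2Z-alkene, quinoline limiting over-reduction and hydrogenolysis of the propargylic oxiranes and the vinyl bromide.

**Step 12**
Reactants: 18 methyl (2Z,4S)-2-(acetoxymethyl)-3-bromo-5-[(2S,3R)-2-({[tert-butyl(dimethyl)silyl]oxy}methyl)-3-{(Z)-2-[(2R,3S)-3-(hydroxymethyl)-2-methyloxiran-2-yl]ethenyl}oxiran-2-yl]-4-[(2-methylprop-2-enoyl)oxy]pent-2-enoate
Product: 19 methyl (2Z,4S)-2-(acetoxymethyl)-3-bromo-5-[(2S,3R)-2-({[tert-butyl(dimethyl)silyl]oxy}methyl)-3-{(Z)-2-[(2R,3R)-3-formyl-2-methyloxiran-2-yl]ethenyl}oxiran-2-yl]-4-[(2-methylprop-2-enoyl)oxy]pent-2-enoate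
Conditions: Dess–Martin periodinane, NaHCO3, CH2Cl2, 0 °C; used crude
Reagents that add atoms: none
Why: Buffered Dess–Martin oxidation gives the α,β-epoxy aldehyde under non-basic conditions that leave both oxiranes and all esters intact (the C5 descriptor changes to R only because the CIP priorities change).

**Step 13**
Reactants: 19 methyl (2Z,4S)-2-(acetoxymethyl)-3-bromo-5-[(2S,3R)-2-({[tert-butyl(dimethyl)silyl]oxy}methyl)-3-{(Z)-2-[(2R,3R)-3-formyl-2-methyloxiran-2-yl]ethenyl}oxiran-2-yl]-4-[(2-methylprop-2-enoyl)oxy]pent-2-enoate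
Product: 22 14-O-tert-butyldimethylsilyl ether of the target (ten-membered carbocycle fused to the butenolide), via alkenylchromium 20 (not isolated), via chromium alkoxide 21 (not isolated)
Conditions: CrCl2 (10 equiv), NiCl2 (2 mol % relative to chromium), degassed DMSO/THF 1:3, rt, 19 added by syringe pump over 12 h (final 2 mM); aqueous sodium serinate work-up; brief stirring with silica gel to complete lactonisation
Reagents that add atoms: none
Why: Intramolecular Nozaki–Hiyama–Kishi reaction in which nickel-catalysed insertion of divalent chromium into the C7–Br bond turns the normally electrophilic β-carbon of the acrylate into the nucleophilic alkenylchromium 20 (a β-acylvinyl anion, an sp2 homoenolate equivalent), which adds to the electrophilic C6 aldehyde anti to the oxirane C–O bond (polar Felkin–Anh, erythro) in a chain pre-folded by the Z-alkene and the two oxiranes to set 6S, after which alkoxide 21 lactonises onto the cis methyl ester.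

**Step 14**
Reactants: 22 14-O-tert-butyldimethylsilyl ether of the target
Product: 23 target, (1R,4R,5S,6S,8S,10S)-13-acetoxy-1,10:4,5-diepoxy-14-hydroxy-8-(methacryloyloxy)germacra-2Z,7(11)-dien-12,6-olide
Conditions: HF·pyridine, pyridine, THF, 0 °C
Reagents that add atoms: none
Why: Fluoride-driven desilylation under pyridine-buffered conditions frees the C14 hydroxyl without opening the vinyl oxiranes or cleaving the acetate, methacrylate or lactone.

**Compound list**
1 | prop-2-yn-1-ol (propargyl alcohol) | C#CCO | starting material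
2 | allylmagnesium bromide | C=CC[Mg]Br | starting material
3 | 4-(prop-2-en-1-yl)-2,5-dihydro-1,2-oxamagnesole (alkenylmagnesium chelate, Mg on the former terminal alkyne carbon, cis to the CH2O arm) | C=CCC1=C[Mg]OC1 | intermediate
4 | (2Z)-2-(iodomethylidene)pent-4-en-1-ol | OC/C(CC=C)=C\I | intermediate
5 | tert-butyl{[(2Z)-2-(iodomethylidene)pent-4-en-1-yl]oxy}dimethylsilane | CC(C)(C)[Si](C)(C)OC/C(CC=C)=C\I | intermediate
6 | (4Z)-4-({[tert-butyl(dimethyl)silyl]oxy}methyl)-5-iodopent-4-ene-1,2-diol (both C2 epimers) | CC(C)(C)[Si](C)(C)OC/C(CC(O)CO)=C\I | intermediate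
7 | (3Z)-3-({[tert-butyl(dimethyl)silyl]oxy}methyl)-4-iodobut-3-enal | CC(C)(C)[Si](C)(C)OC/C(CC=O)=C\I | intermediate
8 | methyl prop-2-ynoate (methyl propiolate) | C#CC(=O)OC | starting material
9 | methyl (4S,6Z)-6-({[tert-butyl(dimethyl)silyl]oxy}methyl)-4-hydroxy-7-iodohept-6-en-2-ynoate | O[C@H](C#CC(=O)OC)C/C(CO[Si](C)(C)C(C)(C)C)=C/I | intermediate
10 | bromomagnesium allenolate of 9 (C7 bromide, C11 allene centre, 4S carbinol) | COC(O[Mg]Br)=C=C(Br)[C@@H](O)C/C(CO[Si](C)(C)C(C)(C)C)=C/I | intermediate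
11 | methyl (2Z,4S,6Z)-3-bromo-6-({[tert-butyl(dimethyl)silyl]oxy}methyl)-4-hydroxy-2-(hydroxymethyl)-7-iodohepta-2,6-dienoate | O[C@H](/C(Br)=C(\CO)C(=O)OC)C/C(CO[Si](C)(C)C(C)(C)C)=C/I | intermediate
12 | methyl (2Z,4S,6Z)-2-(acetoxymethyl)-3-bromo-6-({[tert-butyl(dimethyl)silyl]oxy}methyl)-4-hydroxy-7-iodohepta-2,6-dienoate | O[C@H](/C(Br)=C(\COC(C)=O)C(=O)OC)C/C(CO[Si](C)(C)C(C)(C)C)=C/I | intermediate
13 | methyl (2Z,4S,6Z)-2-(acetoxymethyl)-3-bromo-6-({[tert-butyl(dimethyl)silyl]oxy}methyl)-7-iodo-4-[(2-methylprop-2-enoyl)oxy]hepta-2,6-dienoate | C=C(C)C(=O)O[C@H](/C(Br)=C(\COC(C)=O)C(=O)OC)C/C(CO[Si](C)(C)C(C)(C)C)=C/I | intermediate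
14 | (2Z)-3-methylpent-2-en-4-yn-1-ol | C#C/C(C)=C\CO | starting material
15 | [(2S,3R)-3-ethynyl-3-methyloxiran-2-yl]methanol | C#C[C@@]1(C)O[C@H]1CO | intermediate
16 | methyl (2Z,4S,6Z)-2-(acetoxymethyl)-3-bromo-6-({[tert-butyl(dimethyl)silyl]oxy}methyl)-9-[(2R,3S)-3-(hydroxymethyl)-2-methyloxiran-2-yl]-4-[(2-methylprop-2-enoyl)oxy]nona-2,6-dien-8-ynoate | C=C(C)C(=O)O[C@H](/C(Br)=C(\COC(C)=O)C(=O)OC)C/C(CO[Si](C)(C)C(C)(C)C)=C/C#C[C@@]1(C)O[C@H]1CO | intermediate
17 | methyl (2Z,4S)-2-(acetoxymethyl)-3-bromo-5-[(2S,3R)-2-({[tert-butyl(dimethyl)silyl]oxy}methyl)-3-{[(2R,3S)-3-(hydroxymethyl)-2-methyloxiran-2-yl]ethynyl}oxiran-2-yl]-4-[(2-methylprop-2-enoyl)oxy]pent-2-enoate | C=C(C)C(=O)O[C@H](/C(Br)=C(\COC(C)=O)C(=O)OC)C[C@@]1(CO[Si](C)(C)C(C)(C)C)O[C@@H]1C#C[C@@]2(C)O[C@H]2CO | intermediate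
18 | methyl (2Z,4S)-2-(acetoxymethyl)-3-bromo-5-[(2S,3R)-2-({[tert-butyl(dimethyl)silyl]oxy}methyl)-3-{(Z)-2-[(2R,3S)-3-(hydroxymethyl)-2-methyloxiran-2-yl]ethenyl}oxiran-2-yl]-4-[(2-methylprop-2-enoyl)oxy]pent-2-enoate | C=C(C)C(=O)O[C@H](/C(Br)=C(\COC(C)=O)C(=O)OC)C[C@@]1(CO[Si](C)(C)C(C)(C)C)O[C@@H]1/C=C\[C@@]2(C)O[C@H]2CO | intermediate
19 | methyl (2Z,4S)-2-(acetoxymethyl)-3-bromo-5-[(2S,3R)-2-({[tert-butyl(dimethyl)silyl]oxy}methyl)-3-{(Z)-2-[(2R,3R)-3-formyl-2-methyloxiran-2-yl]ethenyl}oxiran-2-yl]-4-[(2-methylprop-2-enoyl)oxy]pent-2-enoate | C=C(C)C(=O)O[C@H](/C(Br)=C(\COC(C)=O)C(=O)OC)C[C@@]1(CO[Si](C)(C)C(C)(C)C)O[C@@H]1/C=C\[C@@]2(C)O[C@H]2C=O | intermediate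
20 | alkenyl(dichloro)chromium derived from 19 (C7–Br replaced by C7–CrCl2, trivalent chromium, chromium cis to CO2Me) | C=C(C)C(=O)O[C@H](/C([Cr](Cl)Cl)=C(\COC(C)=O)C(=O)OC)C[C@@]1(CO[Si](C)(C)C(C)(C)C)O[C@@H]1/C=C\[C@@]2(C)O[C@H]2C=O | intermediate
21 | dichlorochromium alkoxide of the ring-closed hydroxy ester (ten-membered ring, 6S oxygen on chromium, C6 cis to CO2Me across C7=C11) | C=C(C)C(=O)O[C@H]1C[C@@]2(CO[Si](C)(C)C(C)(C)C)O[C@@H]2/C=C\[C@@]2(C)O[C@H]2[C@@H](O[Cr](Cl)Cl)/C1=C(/COC(C)=O)C(=O)OC | intermediate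
22 | 14-O-tert-butyldimethylsilyl ether of the target (1R,4R,5S,6S,8S,10S; 2Z) | C=C(C)C(=O)O[C@H]1C[C@@]2(CO[Si](C)(C)C(C)(C)C)O[C@@H]2/C=C\[C@@]2(C)O[C@H]2[C@H]2OC(=O)C(COC(C)=O)=C12 | intermediate
23 | (1R,4R,5S,6S,8S,10S)-13-acetoxy-1,10:4,5-diepoxy-14-hydroxy-8-(methacryloyloxy)germacra-2Z,7(11)-dien-12,6-olide | C=C(C)C(=O)O[C@H]1C[C@@]2(CO)O[C@@H]2/C=C\[C@@]2(C)O[C@H]2[C@H]2OC(=O)C(COC(C)=O)=C12 | target

**Step count and risks**

Total: 14 steps. Longest linear sequence: 13 steps (steps 1–7 and 9–14); step 8 is a one-step side branch.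

The three steps most likely to fail:

Step 13 (ring closure). The tetrasubstituted alkenyl bromide is a slow partner, the alkenylchromium carries a β-acyloxy group that could eliminate to an allene, and the ten-membered ring and the C6 configuration are both decided in one event. Fallback, changing the ring-closing bond while keeping the same polarity-reversed C6–C7 coupling: set out from 13 and 15. Stille coupling of 13 with tributyl(vinyl)stannane (Pd(PPh3)4, CuI, DMF; C–I before C–Br) gives methyl (2Z,4S,6Z)-2-(acetoxymethyl)-3-bromo-6-({[tert-butyl(dimethyl)silyl]oxy}methyl)-4-[(2-methylprop-2-enoyl)oxy]nona-2,6,8-trienoate F5. Shi epoxidation of its trisubstituted alkene gives the vinyl oxirane F6. In parallel, Lindlar reduction of 15 gives [(2S,3R)-3-ethenyl-3-methyloxiran-2-yl]methanol F7, and Dess–Martin oxidation gives (2R,3R)-3-ethenyl-3-methyloxirane-2-carbaldehyde F8. Intermolecular CrCl2/NiCl2 coupling of F6 with F8 (Felkin–Anh control, no ring strain) and lactonisation gives the butenolide diene F9. Ring-closing metathesis of the two vinyl oxiranes (second-generation Grubbs catalyst, or a cyclometalated Z-selective ruthenium catalyst, high dilution) forms the 2Z alkene and comes back to the route at 22.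

Step 5 (bromo-aldol). It is a new extension of the halo-aldol reaction to a β-substituted ynoate with formaldehyde, and the whole route depends on bromine ending up cis to CO2Me. Fallback, enforcing the geometry with a tether: set out from 9. Silylation with (bromomethyl)chlorodimethylsilane (imidazole, CH2Cl2) gives methyl (4S,6Z)-4-{[(bromomethyl)(dimethyl)silyl]oxy}-6-({[tert-butyl(dimethyl)silyl]oxy}methyl)-7-iodohept-6-en-2-ynoate F1. MgBr2·OEt2 then adds bromide to C7, and the allenolate carbon C11 alkylates the silicon-bound CH2Br in a six-membered ring closure that can only place C13 cis to C8, giving methyl (6S)-5-bromo-6-[(2Z)-2-({[tert-butyl(dimethyl)silyl]oxy}methyl)-3-iodoprop-2-en-1-yl]-2,2-dimethyl-3,6-dihydro-2H-1,2-oxasiline-4-carboxylate F2. Tamao–Fleming oxidation (H2O2, KF, KHCO3, THF/MeOH) cleaves the Si–C and Si–O bonds and comes back to the route at diol 11.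

Step 11 (semi-hydrogenation). The alkyne sits between two propargylic oxiranes, and the molecule also carries a methacrylate and a vinyl bromide, so over-reduction or hydrogenolysis is possible. Fallback, making the Z-alkene by cross-coupling instead of reduction: set out from 15 and 13. Rhodium-catalysed trans-hydroboration of 15 ([Rh(cod)Cl]2, P(iPr)3, Et3N, pinacolborane) gives [(2S,3R)-3-methyl-3-[(Z)-2-(4,4,5,5-tetramethyl-1,3,2-dioxaborolan-2-yl)ethenyl]oxiran-2-yl]methanol F3. Suzuki–Miyaura coupling with iodide 13 (Pd(PPh3)4, aq. K3PO4, THF, rt; C–I before C–Br) gives methyl (2Z,4S,6Z,8Z)-2-(acetoxymethyl)-3-bromo-6-({[tert-butyl(dimethyl)silyl]oxy}methyl)-9-[(2R,3S)-3-(hydroxymethyl)-2-methyloxiran-2-yl]-4-[(2-methylprop-2-enoyl)oxy]nona-2,6,8-trienoate F4. Shi epoxidation of its trisubstituted alkene (same facial sense as in step 10) comes back to the route at 18.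

**Further compounds**
F1 | step 5 | methyl (4S,6Z)-4-{[(bromomethyl)(dimethyl)silyl]oxy}-6-({[tert-butyl(dimethyl)silyl]oxy}methyl)-7-iodohept-6-en-2-ynoate | BrC[Si](C)(C)O[C@H](C#CC(=O)OC)C/C(CO[Si](C)(C)C(C)(C)C)=C/I
F2 | step 5 | methyl (6S)-5-bromo-6-[(2Z)-2-({[tert-butyl(dimethyl)silyl]oxy}methyl)-3-iodoprop-2-en-1-yl]-2,2-dimethyl-3,6-dihydro-2H-1,2-oxasiline-4-carboxylate | COC(=O)C1=C(Br)[C@H](C/C(CO[Si](C)(C)C(C)(C)C)=C/I)O[Si](C)(C)C1
F3 | step 11 | [(2S,3R)-3-methyl-3-[(Z)-2-(4,4,5,5-tetramethyl-1,3,2-dioxaborolan-2-yl)ethenyl]oxiran-2-yl]methanol | CC1(C)OB(/C=C\[C@@]2(C)O[C@H]2CO)OC1(C)C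
F4 | step 11 | methyl (2Z,4S,6Z,8Z)-2-(acetoxymethyl)-3-bromo-6-({[tert-butyl(dimethyl)silyl]oxy}methyl)-9-[(2R,3S)-3-(hydroxymethyl)-2-methyloxiran-2-yl]-4-[(2-methylprop-2-enoyl)oxy]nona-2,6,8-trienoate | C=C(C)C(=O)O[C@H](/C(Br)=C(\COC(C)=O)C(=O)OC)C/C(CO[Si](C)(C)C(C)(C)C)=C/C=C\[C@@]1(C)O[C@H]1CO
F5 | step 13 | methyl (2Z,4S,6Z)-2-(acetoxymethyl)-3-bromo-6-({[tert-butyl(dimethyl)silyl]oxy}methyl)-4-[(2-methylprop-2-enoyl)oxy]nona-2,6,8-trienoate | C=C(C)C(=O)O[C@H](/C(Br)=C(\COC(C)=O)C(=O)OC)C/C(CO[Si](C)(C)C(C)(C)C)=C/C=C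
F6 | step 13 | methyl (2Z,4S)-2-(acetoxymethyl)-3-bromo-5-[(2S,3R)-2-({[tert-butyl(dimethyl)silyl]oxy}methyl)-3-ethenyloxiran-2-yl]-4-[(2-methylprop-2-enoyl)oxy]pent-2-enoate | C=C(C)C(=O)O[C@H](/C(Br)=C(\COC(C)=O)C(=O)OC)C[C@@]1(CO[Si](C)(C)C(C)(C)C)O[C@@H]1C=C
F7 | step 13 | [(2S,3R)-3-ethenyl-3-methyloxiran-2-yl]methanol | C=C[C@@]1(C)O[C@H]1CO
F8 | step 13 | (2R,3R)-3-ethenyl-3-methyloxirane-2-carbaldehyde | C=C[C@@]1(C)O[C@H]1C=O
F9 | step 13 | butenolide diene: 22 opened between C2 and C3, each of C2 and C3 carrying a terminal CH2 (two vinyl oxiranes) | C=C(C)C(=O)O[C@@H](C[C@@]1(CO[Si](C)(C)C(C)(C)C)O[C@@H]1C=C)C1=C(COC(C)=O)C(=O)O[C@@H]1[C@@H]1O[C@]1(C)C=C
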